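The readings were computed from invented constants, noise included.

A small charge: E at 0.41 M, D at 1.05 equiv and Q at 1.00 equiv, at 110 °C, closed and stirred, while we read J.

all flasks: E 0.41 M; D 1.05 equiv; temperature 110 °C

| flask | Q | remark | time |
|---|---|---|---|
| midnight | 1 equiv | the very flask that is asked about, followed so far |  |
| flask | 1.00 equiv |  | 6.0 min |

- midnight (time / min: J / %): 0.500: 7.7; 0.833: 10.9; 1.50: 14.7; 3.00: 19.6; 6.00: 22.6

(readings scatter by 0.5 percentage points)

- red: at 6.0 min take out 90% of the J then present, then wait 12 min
- blue: at 6.0 min raise the temperature by 25 K, then wait 12 min
- amber: at 6.0 min add D, 50.0% of the amount charged, then wait 12 min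
- violet: change nothing and wait 12 min more

- J, in percent of the E first charged, at 6.0 min
- what to do for the largest gain in J; "none" if nothing gains more than 2 percentage points (red / blue / amber / violet / none)
- J present, with what was taken out counted in, in percent of the E first charged, after amber
- J present, with what was taken out counted in, in percent of the E first charged, after violet

- J that was removed still counts
- the earlier runs do not show what temperature does; that part of a forecast is a guess
- additions bring no volume worth counting

Between the last two readings of the midnight run J gains 0.0100 /min of the E charged; this gain per minute is what we carry, the creep. For violet we bracket J after 12 min more.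

From above, first hold the creep:

J = 22.6% + creep × 12 min = 34.6%

But if J comes from E and D one for one, the pace follows [E][D]. So we let each shrink as 1 − J, average the pace at both ends, and put each answer back in:

first round: 32.9%

second round: 33.1%

From below, the window before gained 0.0327 /min, so the pace fell to 0.306 of itself as time doubled. If it keeps falling so:

J = 25.0%

We commit to 22.6% now and to the top for violet, since the foot leans on one ratio of two slopes. Yet an error in the reading at 3.00 min reaches the held line multiplied by 4.00. The curve of J does not show what pulls the pace down, so we give no figure for red or amber, and blue is a guess.

The forecast gave 22.7%, red, 31.5% after amber and 25% after violet, at the foot of our bracket, judging that “the tail is slow”.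

The flask gives 22.9% now, and blue gains most, 29 percentage points, against 22 points for red, 13 points for violet and 9.3 points for amber. J stands at 32.2% after amber and 35.6% after violet, 2.5 points over our top.

    E + D ⇌ Q + J (K = 52.0, k = 0.00770 /M/s, Ea = 77.0 kJ/mol, ΔH = 0 kJ/mol)
    J + D ⇌ Q + Z (K = 11.0, k = 0.0240 /M/s, Ea = 63.0 kJ/mol, ΔH = −13.0 kJ/mol)
    J → G (k = 3.60 × 10⁻⁶ /s, Ea = 118 kJ/mol)
    (constants at 110 °C)

Waiting ran at 0.0106 /min, close to the creep, so this flask had not come to rest. Read at 25 min, the same flask holds 40.4% of J, and the creep from 6.0 min reckons 41.6%. Left to 60.0 min, J still gains 27 points over the present figure and reaches 49.5%, but from 25 min on the pace averages 0.002600 /min, less than the creep. At that time E stands at 26.6% of the E charged, and D at 7.90% of its own charge.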